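## Retrosynthetic overview

1. The route rests on the C10'=C11' Z double bond of the C15 side chain on C6 of the 2,5-dihydroxy-3-methyl-1,4-benzoquinone ring. It carries a butyl end (C12'–C15') and a nine-methylene tether (C1'–C9'), so it is treated as acetylene placed between a butyl nucleophile and a primary iodide.
2. Key disconnections, both made in one flask: C11'–C12' by syn-carbocupration of acetylene with lithium dibutylcuprate, and C9'–C10' by alkylation of the Z-hexenylcuprate with the 9-iodononyl arene.
3. The quinone is carried as a 1,2,4,5-tetramethoxyarene. Its C3–CH3 and C6–C1' bonds come from two successive ortho-lithiation/alkylation steps on 1,2,4,5-tetramethoxybenzene (MeI, then excess 1,9-dibromononane, then Br to I).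
4. End game: Ce(IV) oxidation to the 2,5-dimethoxyquinone, then hydroxide hydrolysis of the two vinylogous esters.
5. Ring order: no ring is formed. The single six-membered carbocycle is bought with the starting arene.

Key step: step 4

Assumption: the target has no stereocentre and is achiral, so "single enantiomer" is read as the single Z isomer of the C10'=C11' double bond.

## Route

Step 1
Reactants: 1 1,2,4,5-tetramethoxybenzene; 2 n-butyllithium (base)
Product: 4 1,2,4,5-tetramethoxy-3-methylbenzene, via (2,3,5,6-tetramethoxyphenyl)lithium 3 (not isolated)
Conditions: n-BuLi (1.05 equiv), THF, 0 °C → rt; MeI, −78 °C → rt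
Reagents that add atoms: iodomethane, CI
Why: Directed ortho-lithiation followed by SN2 methylation: each free ring C–H of 1 lies between two methoxy groups that coordinate lithium and acidify it, and one equivalent of base should stop the sequence at the mono-methyl stage.

Step 2
Reactants: 4 1,2,4,5-tetramethoxy-3-methylbenzene; 2 n-butyllithium (base); 5 1,9-dibromononane
Product: 7 1-(9-bromononyl)-2,3,5,6-tetramethoxy-4-methylbenzene, via (2,3,5,6-tetramethoxy-4-methylphenyl)lithium 6 (not isolated)
Conditions: n-BuLi (1.05 equiv), THF, 0 °C → rt; cannulated into 5 (4 equiv), THF/HMPA, −78 °C → rt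
Reagents that add atoms: none
Why: The same directed ortho-lithiation removes the only ring proton left in 4, and SN2 alkylation of aryllithium 6 by a primary bromide, sped up by HMPA and run by inverse addition into a large excess of the symmetrical dibromide, should favour substitution at one chain end only.

Step 3
Reactants: 7 1-(9-bromononyl)-2,3,5,6-tetramethoxy-4-methylbenzene
Product: 8 1-(9-iodononyl)-2,3,5,6-tetramethoxy-4-methylbenzene
Conditions: NaI (3 equiv), acetone, reflux
Reagents that add atoms: sodium iodide, [Na+].[I-]
Why: Finkelstein halide exchange, an SN2 reaction driven by precipitation of sodium bromide from acetone, gives the softer and more reactive iodide that the cuprate alkylation needs, and nothing else in 7 reacts with iodide.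

Step 4
Reactants: 2 n-butyllithium; 9 acetylene; 8 1-(9-iodononyl)-2,3,5,6-tetramethoxy-4-methylbenzene
Product: 12 1,2,4,5-tetramethoxy-3-methyl-6-[(Z)-pentadec-10-enyl]benzene, via lithium dibutylcuprate 10 (not isolated), via lithium bis[(Z)-hex-1-enyl]cuprate 11 (not isolated)
Conditions: 2 (4 equiv), CuBr·SMe2 (2 equiv), Et2O, −35 °C; 9 (4 equiv, acetone-free), −50 → −25 °C; 8 (1 equiv), THF, HMPA, P(OEt)3, −40 °C → rt; aq NH4Cl/NH3
Reagents that add atoms: copper(I) bromide–dimethyl sulfide complex, CSC.[Cu]Br (copper enters 10 and 11 only, not 12)
Why: Two equivalents of 2 and CuBr·SMe2 give the Gilman reagent 10, and in ether each of its two Bu–Cu bonds adds to one molecule of acetylene through a four-centre syn insertion that forms C11'–C12' and leaves butyl and copper cis on the new double bond, giving 11. Iodide 8 then reacts at copper (SN2-type oxidative addition, then reductive elimination), and C9'–C10' forms with retention at the alkenyl carbon. The closest known reaction type is the Normant carbocupration of acetylene followed by alkylation of the Z-dialkenylcuprate with a primary iodide, the standard way to Z-alkene pheromone chains. No ring closes and no stereocentre is made; the one stereoelement, the Z geometry of C10'=C11', is controlled by the syn mechanism of insertion and by the retentive coupling, not by a competition between isomers. The step needs one insertion per butyl group and a configurationally stable alkenylcuprate, which two equivalents of acetylene per copper, ether as solvent (THF would favour deprotonation of acetylene) and temperatures at or below −25 °C until 8 is added should secure, while HMPA speeds the alkylation and P(OEt)3 keeps the alkenylcopper by-product from thermal dimerisation. Only one alkenyl ligand of 11 is transferred, so the cuprate is used in excess over 8, whose unhindered primary iodide sits nine carbons from a tetramethoxyarene that has no acidic proton and no site open to a cuprate.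

Step 5
Reactants: 12 1,2,4,5-tetramethoxy-3-methyl-6-[(Z)-pentadec-10-enyl]benzene
Product: 13 2,5-dimethoxy-3-methyl-6-[(Z)-pentadec-10-enyl]-1,4-benzoquinone
Conditions: (NH4)2Ce(NO3)6 (2.5 equiv), MeCN/H2O, 0 °C, short reaction time
Reagents that add atoms: water, O
Why: Ceric ammonium nitrate oxidative demethylation of a 1,4-dimethoxyarene: two one-electron oxidations with capture by water at a para pair of methoxy-bearing carbons expel two methanol, both para pairs lead to the same 2,5-dimethoxyquinone, and the very electron-rich, fully substituted ring is oxidised much faster than the isolated Z-alkene.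

Step 6
Reactants: 13 2,5-dimethoxy-3-methyl-6-[(Z)-pentadec-10-enyl]-1,4-benzoquinone
Product: 15 2,5-dihydroxy-3-methyl-6-[(Z)-pentadec-10-enyl]-1,4-benzoquinone (target), via disodium quinone-2,5-diolate 14 (not isolated)
Conditions: 2 M aq NaOH, EtOH, reflux, N2; then 2 M HCl, 0 °C
Reagents that add atoms: sodium hydroxide, [Na+].[OH-]
Why: Each remaining methoxy group is a vinylogous methyl ester, so hydroxide replaces it by conjugate addition–elimination to give the delocalised dianion 14, which acid protonates to 15, while the unactivated Z-alkene is untouched by aqueous base or cold dilute acid.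

## Compound list

1 | 1,2,4,5-tetramethoxybenzene | COc1cc(OC)c(OC)cc1OC | starting material
2 | n-butyllithium | [Li]CCCC | starting material
3 | (2,3,5,6-tetramethoxyphenyl)lithium | [Li]c1c(OC)c(OC)cc(OC)c1OC | intermediate
4 | 1,2,4,5-tetramethoxy-3-methylbenzene | COc1cc(OC)c(OC)c(C)c1OC | intermediate
5 | 1,9-dibromononane | BrCCCCCCCCCBr | starting material
6 | (2,3,5,6-tetramethoxy-4-methylphenyl)lithium | [Li]c1c(OC)c(OC)c(C)c(OC)c1OC | intermediate
7 | 1-(9-bromononyl)-2,3,5,6-tetramethoxy-4-methylbenzene | COc1c(C)c(OC)c(OC)c(CCCCCCCCCBr)c1OC | intermediate
8 | 1-(9-iodononyl)-2,3,5,6-tetramethoxy-4-methylbenzene | COc1c(C)c(OC)c(OC)c(CCCCCCCCCI)c1OC | intermediate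
9 | acetylene | C#C | starting material
10 | lithium dibutylcuprate | CCCC[Cu-]CCCC.[Li+] | intermediate
11 | lithium bis[(Z)-hex-1-enyl]cuprate | CCCC/C=C\[Cu-]/C=C\CCCC.[Li+] | intermediate
12 | 1,2,4,5-tetramethoxy-3-methyl-6-[(Z)-pentadec-10-enyl]benzene | COc1c(C)c(OC)c(OC)c(CCCCCCCCC/C=C\CCCC)c1OC | intermediate
13 | 2,5-dimethoxy-3-methyl-6-[(Z)-pentadec-10-enyl]-1,4-benzoquinone | CCCC/C=C\CCCCCCCCCC1=C(OC)C(=O)C(C)=C(OC)C1=O | intermediate
14 | disodium 3-methyl-6-[(Z)-pentadec-10-enyl]-1,4-benzoquinone-2,5-diolate (disodium quinone-2,5-diolate) | CCCC/C=C\CCCCCCCCCC1=C([O-])C(=O)C(C)=C([O-])C1=O.[Na+].[Na+] | intermediate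
15 | 2,5-dihydroxy-3-methyl-6-[(Z)-pentadec-10-enyl]-1,4-benzoquinone | CCCC/C=C\CCCCCCCCCC1=C(O)C(=O)C(C)=C(O)C1=O | target

## Step count

Total step count: 6
Longest linear sequence: 6 steps (1 → 4 → 7 → 8 → 12 → 13 → 15)

## Steps most likely to fail

**Step 4.** The three-component coupling may suffer in several ways:
- incomplete insertion, which leaves butyl ligands that compete in the alkylation;
- a second acetylene insertion;
- proton transfer from acetylene to the cuprate;
- thermal decay of the alkenylcopper species before the rather slow alkylation is over.

The fallback sets out from 8 and comes back at 12. It makes the Z-alkene by alkyne semihydrogenation instead. Hex-1-yne is deprotonated with 2 in THF to lithium hex-1-ynide F1. This is alkylated by iodide 8 in THF/DMPU to give 1,2,4,5-tetramethoxy-3-methyl-6-(pentadec-10-ynyl)benzene F2. Hydrogenation of F2 over Lindlar catalyst with quinoline delivers both hydrogens to one face of the alkyne and should give 12.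

**Step 2.** SN2 attack by an aryllithium flanked by two methoxy groups may be slow. Lithium–bromine exchange, E2 elimination and a second substitution at the far chain end could then compete.

The fallback sets out from 4 (through aryllithium 6) and comes back at 7. It replaces the substitution by a carbonyl addition and an ionic deoxygenation. Commercial 9-bromononan-1-ol is oxidised (Dess–Martin periodinane, CH2Cl2) to 9-bromononanal F3. Aryllithium 6 adds to F3 at −78 °C in THF, and a quench with aq NH4Cl gives racemic 9-bromo-1-(2,3,5,6-tetramethoxy-4-methylphenyl)nonan-1-ol F4. Et3SiH/TFA in CH2Cl2 at 0 °C then reduces the strongly stabilised benzylic cation. This removes the transient stereocentre and gives 7 with the primary bromide intact.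

**Step 5.** Ce(IV) and nitrate may attack the alkene or the benzylic positions, or the acidic medium may start uncontrolled partial hydrolysis of the product.

The fallback sets out from 12 and comes back at 13. It separates the oxidation from the unmasking. Constant-current anodic oxidation of 12 at a platinum anode in KOH/MeOH (undivided cell, 0 °C) works at a potential far below that of an isolated alkene. It should give the quinone bis(dimethyl ketal) 1,3,3,4,6,6-hexamethoxy-2-methyl-5-[(Z)-pentadec-10-enyl]cyclohexa-1,4-diene F5. Mild hydrolysis of both ketals (dilute aqueous acetic acid in acetone, rt) then gives 13.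

## Further compounds

F1 | step 4 | lithium hex-1-ynide | [Li]C#CCCCC
F2 | step 4 | 1,2,4,5-tetramethoxy-3-methyl-6-(pentadec-10-ynyl)benzene | COc1c(C)c(OC)c(OC)c(CCCCCCCCCC#CCCCC)c1OC
F3 | step 2 | 9-bromononanal | BrCCCCCCCCC=O
F4 | step 2 | 9-bromo-1-(2,3,5,6-tetramethoxy-4-methylphenyl)nonan-1-ol (racemic) | COc1c(C)c(OC)c(OC)c(C(O)CCCCCCCCBr)c1OC
F5 | step 5 | 1,3,3,4,6,6-hexamethoxy-2-methyl-5-[(Z)-pentadec-10-enyl]cyclohexa-1,4-diene | CCCC/C=C\CCCCCCCCCC1=C(OC)C(OC)(OC)C(C)=C(OC)C1(OC)OC
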